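**Assumption:** the SMILES is read as (2S)-sigmoidin A; carbonate 3 and chromone 5 are taken as purchasable (3 is otherwise one step from 2-methylbut-3-en-2-ol and Boc2O).

## Retrosynthetic overview

1. Ring B comes from catechol (1): para-bromination gives 4-bromocatechol (2), and Pd-catalysed double O-tert-prenylation with carbonate 3 gives the bis(1,1-dimethylallyl) ether 4.
2. The C2–C1′ bond and the only stereocentre are made together: the arylzinc from 4 adds enantioselectively (Rh/(S)-BINAP) to 5,7-dihydroxychromone (5), silylated in situ, dearomatising the pyranone to give (S)-flavanone 6.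
3. Both C-prenyl groups of sigmoidin A (7) are installed last by a double aromatic Claisen rearrangement of 6 (O3′→C2′, O4′→C5′).
4. No ring is built: the A/C bicycle is bought as 5 and ring B is catechol. No isolated protecting groups are used.

## Route

**Step 1**
Reactants: 1, catechol (benzene-1,2-diol)
Product: 2, 4-bromobenzene-1,2-diol
Conditions: NBS (1.0 equiv), HBF4·OEt2, MeCN, −30 °C → rt
Reagents that add atoms: N-bromosuccinimide, O=C1CCC(=O)N1Br
Why: Electrophilic aromatic bromination para to a hydroxyl; C4 and C5 of catechol are symmetry-equivalent, so one monobromide forms and the symmetry of the feedstock is broken (no stereocentre).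

**Step 2**
Reactants: 2, 4-bromobenzene-1,2-diol; 3, tert-butyl (2-methylbut-3-en-2-yl) carbonate
Product: 4, 4-bromo-1,2-bis[(2-methylbut-3-en-2-yl)oxy]benzene
Conditions: 3 (3 equiv), Pd(PPh3)4 (5 mol %), 4 Å MS, THF, 0–5 °C → rt; purify on Et3N-deactivated silica, store cold
Reagents that add atoms: 3, CC(C)(C)OC(=O)OC(C)(C)C=C (delivers two C5H9 groups; CO2 and t-BuOH are lost)
Why: Decarboxylative Tsuji–Trost O-allylation, in which the phenoxide attacks the tertiary terminus of the 1,1-dimethyl-π-allyl-Pd (kinetic branched ether, precedented for catechol-type bis-ethers), while the electron-rich Ar–Br is inert to Pd(0)/PPh3 at or below rt.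

**Step 3 (key step)**
Reactants: 4, 4-bromo-1,2-bis[(2-methylbut-3-en-2-yl)oxy]benzene (2.2 equiv); 5, 5,7-dihydroxy-4H-chromen-4-one
Product: 6, (2S)-2-{3,4-bis[(2-methylbut-3-en-2-yl)oxy]phenyl}-5,7-dihydroxy-2,3-dihydro-4H-chromen-4-one
Conditions: (a) 4, t-BuLi (2 equiv per Br), THF, −78 °C; ZnCl2, −78 → 0 °C. (b) 5, BSA (2.4 equiv), THF, 50 °C. (c) a + b, [RhCl((S)-binap)]2 (3 mol %), TMSCl (2.5 equiv), THF, 20 °C. (d) AcOH/MeOH/H2O, 0 °C → rt
Reagents that add atoms: none (Li, Zn and TMS are lost; the C3–H comes from the work-up)
Why: Proposed new method: the Rh(I)/BINAP-catalysed asymmetric 1,4-addition of ArZnCl with TMSCl trapping (closest known type: Hayashi's additions to 4-quinolones and 2,3-dihydro-4-pyridones, and Rh-catalysed arylboron additions to chromones) is extended to the transiently bis-O-silylated chromone; Ar–Rh(binap) carbometalates C2=C3 with aryl delivered to C2, dearomatising the pyranone, the Rh enolate is silylated to a 4-silyloxy-2H-chromene that cannot ring-open to the chalcone (so no racemisation or double addition), and (S)-BINAP is expected to give (2S) by the facial model that gives (S)-3-arylcyclohexanones (use (R)-BINAP if CD/chiral HPLC shows the opposite sense).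

**Step 4**
Reactants: 6, (2S)-2-{3,4-bis[(2-methylbut-3-en-2-yl)oxy]phenyl}-5,7-dihydroxy-2,3-dihydro-4H-chromen-4-one
Product: 7, sigmoidin A, (2S)-2-[3,4-dihydroxy-2,5-bis(3-methylbut-2-en-1-yl)phenyl]-5,7-dihydroxy-2,3-dihydro-4H-chromen-4-one
Conditions: degassed PhMe (0.02 M), 110 °C, sealed tube, Ar, dark
Reagents that add atoms: none (isomerisation)
Why: Double aromatic Claisen ([3,3]) rearrangement of the tert-allyl aryl ethers: each ether has only one free ortho C–H (O3′→C2′, O4′→C5′), the allyl inversion turns 1,1-dimethylallyl into a normal prenyl group, and the neutral aprotic conditions leave C2 (set in step 3) untouched.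

## Compound list

1 | catechol (benzene-1,2-diol) | Oc1ccccc1O | starting material
2 | 4-bromobenzene-1,2-diol | Oc1ccc(Br)cc1O | intermediate
3 | tert-butyl (2-methylbut-3-en-2-yl) carbonate | CC(C)(C)OC(=O)OC(C)(C)C=C | starting material
4 | 4-bromo-1,2-bis[(2-methylbut-3-en-2-yl)oxy]benzene | C=CC(C)(C)Oc1ccc(Br)cc1OC(C)(C)C=C | intermediate
5 | 5,7-dihydroxy-4H-chromen-4-one | O=c1ccoc2cc(O)cc(O)c12 | starting material
6 | (2S)-2-{3,4-bis[(2-methylbut-3-en-2-yl)oxy]phenyl}-5,7-dihydroxy-2,3-dihydro-4H-chromen-4-one | C=CC(C)(C)Oc1ccc([C@@H]2CC(=O)c3c(O)cc(O)cc3O2)cc1OC(C)(C)C=C | intermediate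
7 | sigmoidin A, (2S)-2-[3,4-dihydroxy-2,5-bis(3-methylbut-2-en-1-yl)phenyl]-5,7-dihydroxy-2,3-dihydro-4H-chromen-4-one | CC(C)=CCc1cc([C@@H]2CC(=O)c3c(O)cc(O)cc3O2)c(CC=C(C)C)c(O)c1O | target

## Step count and risks

Total steps: 4. Longest linear sequence: 4 (1 → 2 → 4 → 6 → 7).

Steps most likely to fail, with fallbacks:

1. **Step 3** (unprecedented arylzinc/chromone combination; conversion, ee, or incomplete silylation of the chelated 5-OH). Fallback: switch to an isolated, protected pair. Convert 4 to the arylboronic acid (t-BuLi, B(OiPr)3), protect 5 as 5,7-bis(MOM)chromone, and join them by the established aqueous Rh(I)–OH/chiral bisphosphine arylboronic acid addition to chromones. Then Claisen and mild acidic MOM removal (+3 steps).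

2. **Step 4** (competing ipso-Claisen/Cope to C6′ or Claisen/Diels–Alder caging, prenyl transfer to the nucleophilic A ring, partial racemisation on heating). Fallback: move the rearrangement ahead of the coupling. Rearrange bromide 4 to 4-bromo-3,6-diprenylcatechol, where there is no stereocentre or A ring and isomers can be separated. Protect it as the bis-MOM ether, use the pre-prenylated aryl nucleophile in the Rh step, and finish with acidic deprotection.

3. **Step 2** (linear O-prenyl or C-allylated by-products, incomplete second etherification next to the first tertiary ether). Fallback: build the ethers without π-allyl chemistry. Cu-catalysed O-alkylation with 3-chloro-3-methylbut-1-yne (CuCl2, DBU) gives the bis(1,1-dimethylpropargyl) ether, and Lindlar semi-hydrogenation then gives 4 (+1 step).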